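**Retrosynthetic overview**

- The strategy rests on ring A, the 2,4-dihydroxyphenyl ring (C1'–C6'): its acyl carbon sits on C1' and its oxygens on C2' and C4', the pattern left when an acetoacetate-derived 1,3-dioxygenated diene (C2'–C5') adds across a terminal ynone (C1', C6').
- Target ⇐ 8-O-silyl ether (fluoride) ⇐ [4+2] cycloaddition/loss of methanol between the ring-B/C ynone and 1-methoxy-1,3-bis(trimethylsilyloxy)buta-1,3-diene, forming C1'–C2' and C5'–C6'.
- Ynone ⇐ Weinreb amide + ethynylmagnesium bromide ⇐ saturated ester ⇐ Wittig olefination/copper hydride 1,4-reduction of the chromene aldehyde.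
- Chromene aldehyde ⇐ one-pot double Claisen rearrangement of the 3-O-(1,1-dimethylallyl) 4-O-(1,1-dimethylpropargyl) diether of 3,4-dihydroxybenzaldehyde (prenyl to C7, pyran ring C closed).
- Ring order: ring B (benzene, purchased) → ring C (pyran, step 4) → ring A (resorcinol, step 12).

Key step: step 12

Remark on the chemistry: the target has no stereocentre. Enol ether 17 is used as an E/Z mixture and diene 18 is drawn as the Z ketene acetal; both geometries are erased in step 12. Carbonate 5 is prepared (step 2) rather than assumed to be purchasable.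

**Route**

Step 1
Reactants: 1 3,4-dihydroxybenzaldehyde; 2 3-chloro-3-methylbut-1-yne
Product: 3 3-hydroxy-4-[(2-methylbut-3-yn-2-yl)oxy]benzaldehyde
Conditions: DBU (1.1 equiv), CuCl2·2H2O (cat.), MeCN, 0 °C to rt
Reagents that add atoms: none
Why: Copper-catalysed O-propargylation of a phenol with a tertiary propargylic chloride; one equivalent of base ionises only the more acidic 4-OH para to the formyl group, so that oxygen should be alkylated selectively.

Step 2
Reactants: 4 2-methylbut-3-en-2-ol
Product: 5 tert-butyl 2-methylbut-3-en-2-yl carbonate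
Conditions: n-BuLi, THF, −78 °C; Boc2O, −78 °C to rt
Reagents that add atoms: di-tert-butyl dicarbonate CC(C)(C)OC(=O)OC(=O)OC(C)(C)C
Why: Acylation of a lithium tertiary alkoxide with the dicarbonate is the standard route to mixed allylic carbonates.

Step 3
Reactants: 3 3-hydroxy-4-[(2-methylbut-3-yn-2-yl)oxy]benzaldehyde; 5 tert-butyl 2-methylbut-3-en-2-yl carbonate
Product: 6 3-[(2-methylbut-3-en-2-yl)oxy]-4-[(2-methylbut-3-yn-2-yl)oxy]benzaldehyde
Conditions: Pd(PPh3)4 (cat.), THF, 0 °C
Reagents that add atoms: none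
Why: Decarboxylative Tsuji–Trost O-allylation in which the phenoxide attacks the more substituted terminus of the 1,1-dimethylallyl palladium complex under kinetic control at low temperature, giving the tertiary (reverse-prenyl) aryl ether.

Step 4
Reactants: 6 3-[(2-methylbut-3-en-2-yl)oxy]-4-[(2-methylbut-3-yn-2-yl)oxy]benzaldehyde
Product: 8 8-hydroxy-2,2-dimethyl-7-(3-methylbut-2-en-1-yl)-2H-chromene-6-carbaldehyde, via ortho-prenyl phenol 7 (not isolated)
Conditions: PhNEt2, 120 °C then 185 °C
Reagents that add atoms: none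
Why: Two aromatic Claisen rearrangements in sequence: the tertiary allyl ether shifts [3,3] with allylic inversion to its only free ortho carbon (between CHO and O) to give the prenyl group, then the propargyl ether rearranges to its only free ortho carbon and closes pyran ring C by 1,5-hydrogen shift and 6π oxa-electrocyclisation.

Step 5
Reactants: 8 8-hydroxy-2,2-dimethyl-7-(3-methylbut-2-en-1-yl)-2H-chromene-6-carbaldehyde
Product: 9 8-[(tert-butyldimethylsilyl)oxy]-2,2-dimethyl-7-(3-methylbut-2-en-1-yl)-2H-chromene-6-carbaldehyde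
Conditions: TBSCl, imidazole, DMF, rt to 40 °C
Reagents that add atoms: tert-butyldimethylsilyl chloride CC(C)(C)[Si](C)(C)Cl
Why: Standard imidazole-promoted silylation of a phenol; the silyl ether removes the acidic proton that would destroy the organomagnesium reagents and the silyl ketene acetal used later.

Step 6
Reactants: 9 8-[(tert-butyldimethylsilyl)oxy]-2,2-dimethyl-7-(3-methylbut-2-en-1-yl)-2H-chromene-6-carbaldehyde; 10 methyl (triphenylphosphoranylidene)acetate
Product: 11 methyl (2E)-3-{8-[(tert-butyldimethylsilyl)oxy]-2,2-dimethyl-7-(3-methylbut-2-en-1-yl)-2H-chromen-6-yl}prop-2-enoate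
Conditions: toluene, 100 °C
Reagents that add atoms: none
Why: Wittig olefination with a stabilised ylide is E-selective and runs under neutral conditions that leave the aryl silyl ether intact.

Step 7
Reactants: 11 methyl (2E)-3-{8-[(tert-butyldimethylsilyl)oxy]-2,2-dimethyl-7-(3-methylbut-2-en-1-yl)-2H-chromen-6-yl}prop-2-enoate
Product: 12 methyl 3-{8-[(tert-butyldimethylsilyl)oxy]-2,2-dimethyl-7-(3-methylbut-2-en-1-yl)-2H-chromen-6-yl}propanoate
Conditions: Cu(OAc)2·H2O (cat.), 1,2-bis(diphenylphosphino)benzene (cat.), HSiMe(OEt)2, t-BuOH, toluene, rt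
Reagents that add atoms: none
Why: Copper hydride conjugate reduction adds hydride only to the electron-poor enoate C=C, so the unpolarised prenyl and chromene alkenes should not react.

Step 8
Reactants: 12 methyl 3-{8-[(tert-butyldimethylsilyl)oxy]-2,2-dimethyl-7-(3-methylbut-2-en-1-yl)-2H-chromen-6-yl}propanoate
Product: 13 3-{8-[(tert-butyldimethylsilyl)oxy]-2,2-dimethyl-7-(3-methylbut-2-en-1-yl)-2H-chromen-6-yl}-N-methoxy-N-methylpropanamide
Conditions: MeNH(OMe)·HCl, i-PrMgCl, THF, −20 °C to 0 °C
Reagents that add atoms: N,O-dimethylhydroxylamine hydrochloride CNOC.Cl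
Why: Aminolysis of the methyl ester by the chloromagnesium amide of N,O-dimethylhydroxylamine is the direct ester-to-Weinreb-amide conversion.

Step 9
Reactants: 13 3-{8-[(tert-butyldimethylsilyl)oxy]-2,2-dimethyl-7-(3-methylbut-2-en-1-yl)-2H-chromen-6-yl}-N-methoxy-N-methylpropanamide; 14 ethynylmagnesium bromide
Product: 15 5-{8-[(tert-butyldimethylsilyl)oxy]-2,2-dimethyl-7-(3-methylbut-2-en-1-yl)-2H-chromen-6-yl}pent-1-yn-3-one
Conditions: THF, 0 °C; inverse quench into cold 1 M HCl
Reagents that add atoms: none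
Why: Weinreb ketone synthesis, in which the chelated tetrahedral intermediate prevents double addition and the cold acidic inverse quench protonates the released amine before it can add to the ynone.

Step 10
Reactants: 16 methyl acetoacetate
Product: 17 methyl 3-(trimethylsilyloxy)but-2-enoate (E/Z mixture)
Conditions: TMSCl, Et3N, hexane, rt
Reagents that add atoms: chlorotrimethylsilane C[Si](C)(C)Cl
Why: O-silylation of the enolised β-keto ester with a silyl chloride and a tertiary amine is the standard silyl enol ether formation.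

Step 11
Reactants: 17 methyl 3-(trimethylsilyloxy)but-2-enoate (E/Z mixture)
Product: 18 1-methoxy-1,3-bis(trimethylsilyloxy)buta-1,3-diene
Conditions: LDA, THF, −78 °C; TMSCl, −78 °C to rt; distillation
Reagents that add atoms: chlorotrimethylsilane C[Si](C)(C)Cl
Why: γ-Deprotonation of the vinylogous ester gives the extended enolate, which is trapped on the ester oxygen to give the silyl ketene acetal (dienolate O-silylation).

Step 12
Reactants: 15 5-{8-[(tert-butyldimethylsilyl)oxy]-2,2-dimethyl-7-(3-methylbut-2-en-1-yl)-2H-chromen-6-yl}pent-1-yn-3-one; 18 1-methoxy-1,3-bis(trimethylsilyloxy)buta-1,3-diene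
Product: 21 3-{8-[(tert-butyldimethylsilyl)oxy]-2,2-dimethyl-7-(3-methylbut-2-en-1-yl)-2H-chromen-6-yl}-1-(2,4-dihydroxyphenyl)propan-1-one, via ketal cycloadduct 19 (not isolated), via bis-trimethylsilyl aryl ether 20 (not isolated)
Conditions: 18 (2 equiv), toluene, 0 °C to 60 °C; then 0.5 M HCl, THF, 0 °C
Reagents that add atoms: none
Why: The electron-rich trioxygenated diene 18 and the polarised terminal ynone 15 should combine in a normal-demand, asynchronous [4+2] cycloaddition in which the diene CH2 terminus (largest HOMO coefficient) bonds to the ynone β-carbon (future C6') and the ketene-acetal carbon bonds to the α-carbon (future C1'), giving 1,4-cyclohexadiene 19; 1,4-elimination of methanol across the ketal carbon and the ring CH2 aromatises it to 20, whose two aryl O–SiMe3 bonds are cleaved by the dilute-acid work-up while the hindered tert-butyldimethylsilyl ether stays. The closest known reaction type is the Diels–Alder/aromatisation of 1,1-dioxygenated 3-silyloxybutadienes with acetylenic ketones and esters, which delivers acylresorcinols. Ring A is closed by an intermolecular [4+2] cycloaddition that makes both C1'–C2' and C5'–C6' in one operation, not by cyclisation of a tethered chain. No stereocentre remains, since the ketal carbon of 19 is stereogenic only transiently and the ketene-acetal geometry is erased on aromatisation. The step needs regioselectivity (oxygen ortho and para to the acyl group), secured by matching the β-electrophilic ynone with the nucleophilic diene terminus, and chemoselectivity, which follows because the prenyl and chromene alkenes are electron-rich non-dienophiles, the 8-OH is masked so no acidic proton consumes the diene, and Lewis acids are excluded so the diene does not attack the carbonyl carbon.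

Step 13
Reactants: 21 3-{8-[(tert-butyldimethylsilyl)oxy]-2,2-dimethyl-7-(3-methylbut-2-en-1-yl)-2H-chromen-6-yl}-1-(2,4-dihydroxyphenyl)propan-1-one
Product: 22 1-(2,4-dihydroxyphenyl)-3-[8-hydroxy-2,2-dimethyl-7-(3-methylbut-2-en-1-yl)-2H-chromen-6-yl]propan-1-one (CNP0290651.0)
Conditions: TBAF, AcOH, THF, 0 °C
Reagents that add atoms: none
Why: Fluoride cleavage of the aryl silyl ether under acetic acid buffering is non-acidic and non-oxidising, so the ortho-prenyl phenol should be released without cyclising to a chroman.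

**Compound list**

1 | 3,4-dihydroxybenzaldehyde | O=Cc1ccc(O)c(O)c1 | starting material
2 | 3-chloro-3-methylbut-1-yne | CC(C)(Cl)C#C | starting material
3 | 3-hydroxy-4-[(2-methylbut-3-yn-2-yl)oxy]benzaldehyde | O=Cc1ccc(OC(C)(C)C#C)c(O)c1 | intermediate
4 | 2-methylbut-3-en-2-ol | CC(C)(O)C=C | starting material
5 | tert-butyl 2-methylbut-3-en-2-yl carbonate | CC(C)(C)OC(=O)OC(C)(C)C=C | intermediate
6 | 3-[(2-methylbut-3-en-2-yl)oxy]-4-[(2-methylbut-3-yn-2-yl)oxy]benzaldehyde | O=Cc1ccc(OC(C)(C)C#C)c(OC(C)(C)C=C)c1 | intermediate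
7 | 3-hydroxy-2-(3-methylbut-2-en-1-yl)-4-[(2-methylbut-3-yn-2-yl)oxy]benzaldehyde (not isolated) | O=Cc1ccc(OC(C)(C)C#C)c(O)c1CC=C(C)C | intermediate
8 | 8-hydroxy-2,2-dimethyl-7-(3-methylbut-2-en-1-yl)-2H-chromene-6-carbaldehyde | CC(C)=CCc1c(C=O)cc2c(c1O)OC(C)(C)C=C2 | intermediate
9 | 8-[(tert-butyldimethylsilyl)oxy]-2,2-dimethyl-7-(3-methylbut-2-en-1-yl)-2H-chromene-6-carbaldehyde | CC(C)=CCc1c(C=O)cc2c(c1O[Si](C)(C)C(C)(C)C)OC(C)(C)C=C2 | intermediate
10 | methyl (triphenylphosphoranylidene)acetate | COC(=O)C=P(c1ccccc1)(c1ccccc1)c1ccccc1 | starting material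
11 | methyl (2E)-3-{8-[(tert-butyldimethylsilyl)oxy]-2,2-dimethyl-7-(3-methylbut-2-en-1-yl)-2H-chromen-6-yl}prop-2-enoate | CC(C)=CCc1c(/C=C/C(=O)OC)cc2c(c1O[Si](C)(C)C(C)(C)C)OC(C)(C)C=C2 | intermediate
12 | methyl 3-{8-[(tert-butyldimethylsilyl)oxy]-2,2-dimethyl-7-(3-methylbut-2-en-1-yl)-2H-chromen-6-yl}propanoate | CC(C)=CCc1c(CCC(=O)OC)cc2c(c1O[Si](C)(C)C(C)(C)C)OC(C)(C)C=C2 | intermediate
13 | 3-{8-[(tert-butyldimethylsilyl)oxy]-2,2-dimethyl-7-(3-methylbut-2-en-1-yl)-2H-chromen-6-yl}-N-methoxy-N-methylpropanamide | CC(C)=CCc1c(CCC(=O)N(C)OC)cc2c(c1O[Si](C)(C)C(C)(C)C)OC(C)(C)C=C2 | intermediate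
14 | ethynylmagnesium bromide | C#C[Mg]Br | starting material
15 | 5-{8-[(tert-butyldimethylsilyl)oxy]-2,2-dimethyl-7-(3-methylbut-2-en-1-yl)-2H-chromen-6-yl}pent-1-yn-3-one | CC(C)=CCc1c(CCC(=O)C#C)cc2c(c1O[Si](C)(C)C(C)(C)C)OC(C)(C)C=C2 | intermediate
16 | methyl acetoacetate | CC(=O)CC(=O)OC | starting material
17 | methyl 3-(trimethylsilyloxy)but-2-enoate (E/Z mixture, geometry not defined) | COC(=O)C=C(C)O[Si](C)(C)C | intermediate
18 | 1-methoxy-1,3-bis(trimethylsilyloxy)buta-1,3-diene (Z ketene acetal drawn) | C=C(O[Si](C)(C)C)/C=C(/OC)O[Si](C)(C)C | intermediate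
19 | 3-{8-[(tert-butyldimethylsilyl)oxy]-2,2-dimethyl-7-(3-methylbut-2-en-1-yl)-2H-chromen-6-yl}-1-[6-methoxy-4,6-bis(trimethylsilyloxy)cyclohexa-1,4-dien-1-yl]propan-1-one (racemic at the ketal carbon, not isolated) | CC(C)=CCc1c(CCC(=O)C3=CCC(O[Si](C)(C)C)=CC3(OC)O[Si](C)(C)C)cc2c(c1O[Si](C)(C)C(C)(C)C)OC(C)(C)C=C2 | intermediate
20 | 1-[2,4-bis(trimethylsilyloxy)phenyl]-3-{8-[(tert-butyldimethylsilyl)oxy]-2,2-dimethyl-7-(3-methylbut-2-en-1-yl)-2H-chromen-6-yl}propan-1-one (not isolated) | CC(C)=CCc1c(CCC(=O)c3ccc(O[Si](C)(C)C)cc3O[Si](C)(C)C)cc2c(c1O[Si](C)(C)C(C)(C)C)OC(C)(C)C=C2 | intermediate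
21 | 3-{8-[(tert-butyldimethylsilyl)oxy]-2,2-dimethyl-7-(3-methylbut-2-en-1-yl)-2H-chromen-6-yl}-1-(2,4-dihydroxyphenyl)propan-1-one | CC(C)=CCc1c(CCC(=O)c2ccc(O)cc2O)cc2c(c1O[Si](C)(C)C(C)(C)C)OC(C)(C)C=C2 | intermediate
22 | 1-(2,4-dihydroxyphenyl)-3-[8-hydroxy-2,2-dimethyl-7-(3-methylbut-2-en-1-yl)-2H-chromen-6-yl]propan-1-one | CC(C)=CCc1c(CCC(=O)c2ccc(O)cc2O)cc2c(c1O)OC(C)(C)C=C2 | target

**Step count**

Total: 13 steps. Longest linear sequence: 10 steps (1, 3, 4, 5, 6, 7, 8, 9, 12, 13); steps 2, 10 and 11 are side branches.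

**Steps most likely to fail, with fallbacks**

Step 12. The reaction may stop after the first C–C bond as an open-chain Michael adduct, the terminal ynone may oligomerise, or the ketal carbon may lose silanol instead of methanol and leave a 2'-methyl ether. The fallback makes the aryl–carbonyl bond by organolithium acylation instead of building the ring. It sets out from Weinreb amide 13 and commercial 4-bromoresorcinol. The latter is bis-protected (MOMCl, i-Pr2NEt, CH2Cl2) to 1-bromo-2,4-bis(methoxymethoxy)benzene F1. Bromine–lithium exchange (n-BuLi, THF, −78 °C) gives [2,4-bis(methoxymethoxy)phenyl]lithium F2, which is added to 13 to give the bis-acetal ketone 3-{8-[(tert-butyldimethylsilyl)oxy]-2,2-dimethyl-7-(3-methylbut-2-en-1-yl)-2H-chromen-6-yl}-1-[2,4-bis(methoxymethoxy)phenyl]propan-1-one F3. Brief dilute HCl in MeOH at rt should remove both acetals while the aryl silyl ether, which keeps the C8 oxygen from adding to the prenyl alkene, stays on. The fallback rejoins the route at 21.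

Step 4. The tertiary allyl group may fragment off (phenol plus isoprene) before it migrates, or it may migrate by ipso attack and Cope shift to the para carbon instead of the crowded carbon between CHO and O. The fallback uses a primary allyl group, which cannot ionise, and builds the prenyl terminus afterwards by metathesis. It sets out from 3, which is O-allylated (allyl bromide, K2CO3, DMF) to 3-(prop-2-en-1-yloxy)-4-[(2-methylbut-3-yn-2-yl)oxy]benzaldehyde F4. One heating operation (PhNEt2, 190 °C) rearranges both ethers to 8-hydroxy-2,2-dimethyl-7-(prop-2-en-1-yl)-2H-chromene-6-carbaldehyde F5. Cross-metathesis with excess 2-methylbut-2-ene (second-generation Grubbs catalyst RuCl2(=CHPh)(PCy3)(H2IMes), CH2Cl2, 40 °C) converts the allyl into the prenyl group. The fallback rejoins at 8.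

Step 3. The phenoxide may attack the unsubstituted terminus of the allyl palladium complex, giving the linear prenyl ether (which would later place a reverse-prenyl group on carbon), or the terminal alkyne may interfere with the catalyst. The fallback makes the tertiary allyl ether by alkyne semi-hydrogenation after the pyran ring is closed. It sets out from 3, which is heated alone (PhNEt2, 185 °C) to 8-hydroxy-2,2-dimethyl-2H-chromene-6-carbaldehyde F6. A second propargylation with 2 (DBU, cat. CuCl2·2H2O, MeCN, 0 °C) gives 2,2-dimethyl-8-[(2-methylbut-3-yn-2-yl)oxy]-2H-chromene-6-carbaldehyde F7, which must not be heated at this stage. Semi-hydrogenation (H2, Pd/CaCO3 poisoned with Pb(OAc)2, quinoline, EtOAc) gives 2,2-dimethyl-8-[(2-methylbut-3-en-2-yl)oxy]-2H-chromene-6-carbaldehyde F8. A Claisen rearrangement in toluene at 110 °C then delivers the prenyl group to C7. The fallback rejoins at 8.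

**Further compounds**

F1 | step 12 | 1-bromo-2,4-bis(methoxymethoxy)benzene | COCOc1ccc(Br)c(OCOC)c1
F2 | step 12 | [2,4-bis(methoxymethoxy)phenyl]lithium | [Li]c1ccc(OCOC)cc1OCOC
F3 | step 12 | 3-{8-[(tert-butyldimethylsilyl)oxy]-2,2-dimethyl-7-(3-methylbut-2-en-1-yl)-2H-chromen-6-yl}-1-[2,4-bis(methoxymethoxy)phenyl]propan-1-one | CC(C)=CCc1c(CCC(=O)c3ccc(OCOC)cc3OCOC)cc2c(c1O[Si](C)(C)C(C)(C)C)OC(C)(C)C=C2
F4 | step 4 | 3-(prop-2-en-1-yloxy)-4-[(2-methylbut-3-yn-2-yl)oxy]benzaldehyde | O=Cc1ccc(OC(C)(C)C#C)c(OCC=C)c1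
F5 | step 4 | 8-hydroxy-2,2-dimethyl-7-(prop-2-en-1-yl)-2H-chromene-6-carbaldehyde | C=CCc1c(C=O)cc2c(c1O)OC(C)(C)C=C2
F6 | step 3 | 8-hydroxy-2,2-dimethyl-2H-chromene-6-carbaldehyde | O=Cc1cc(O)c2OC(C)(C)C=Cc2c1
F7 | step 3 | 2,2-dimethyl-8-[(2-methylbut-3-yn-2-yl)oxy]-2H-chromene-6-carbaldehyde | O=Cc1cc(OC(C)(C)C#C)c2OC(C)(C)C=Cc2c1
F8 | step 3 | 2,2-dimethyl-8-[(2-methylbut-3-en-2-yl)oxy]-2H-chromene-6-carbaldehyde | O=Cc1cc(OC(C)(C)C=C)c2OC(C)(C)C=Cc2c1
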